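Remark on the chemistry: ring B is numbered C1–C6 with CO2CH3 on C1, and ring A is numbered C1'–C6' with the depside carbonyl on C1'. Electrophilic bromination of 2-chloro-1,3-dimethoxybenzene would enter at C4 (ortho and para to the methoxy groups), not at C5, so ring A is built here from 3,5-dimethoxytoluene, whose symmetry leaves no regiochemical choice.

## Structural features

The target is a depside: two benzene rings joined by one ester, from the C1' carbonyl of ring A to the C4 oxygen of ring B. Ring A is pentasubstituted (C1' acyl, C2' OH, C3' Cl, C4' OCH3, C6' CH3, only C5' H). Ring B is a methyl orsellinate unit (C1 CO2CH3, C2 OH, C4 O-acyl, C6 CH3). There is no stereocenter, so the whole problem is one of regiochemistry and chemoselectivity. The fragile groups are the aryl ester between the rings (an activated ester towards hydroxide, alkoxide and amines), the methyl ester, the aryl chloride (sensitive to hydrogenolysis over Pd/C) and the two phenols that sit ortho to carbonyl groups. The real difficulties are four: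

- placing chlorine between the two oxygens of ring A;
- keeping O4' methylated while O2' is free;
- forming an ester from a benzoic acid that is blocked at both ortho positions;
- acylating only one of the two oxygens of ring B.

The key step uses the fact that C3(H)–C4(O)–C5(H)–C6(CH3) of ring B is exactly the C3–C6 fragment of 4-hydroxy-6-methyl-2-pyrone. Only C1 and C2 must then be added, as an alkyne that carries the ester and a boron atom which later becomes the C2 hydroxyl. Because the pyrone oxygen is acylated before ring B exists, the choice between the two ring B oxygens never arises.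

## Logic of the disconnections

**19 ⇒ 18.** The O–H bond at C2' is exchanged for O–CH3. A methyl ether lets both ring A oxygens come from one symmetric dimethoxy arene and withstands organolithium reagents and heat, so no separate protection steps are needed. The demand on the forward step is that only the methoxy group ortho to the depside carbonyl is cleaved, and not the C4' methoxy, the methyl ester or the ester between the rings.

**18 ⇒ 17.** The C2–O bond of ring B is exchanged for a C2–B bond. Boron survives the heat of ring formation and is replaced by oxygen at the same carbon, so the C2 oxygen can travel on an alkyne. The forward oxidation must be mild enough for two esters.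

**17 ⇒ 10 + 15 (through 16).** The cuts are C1–C6 and C2–C3 of ring B. This reduces ring B to a pyrone that already holds the C6 methyl and the C4 ester oxygen, plus a two-carbon alkyne, and it leaves the ester between the rings untouched. The forward step must be regioselective (boron to C2, ester to C1), and both partners must tolerate about 160 °C.

**15 ⇒ 11 + 12 (through 13 and 14).** The cut is the C(sp)–B bond. Both pieces are commercial. The forward step needs an acetylide that carries an ester, so it must be run cold and quenched without water.

**10 ⇒ 7 + 8 (through 9).** The cut is the ester C(=O)–O bond between C1' and the pyrone O4. It separates the two halves of the molecule at the stage where both are simple. The forward step must acylate oxygen and not C3 of the pyrone, and must do so with a hindered acyl group.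

**7 ⇒ 4 (through 5 and 6).** The cut is the C1'–CO2H bond. A bromine atom marks the position, so the carboxyl group is placed by halogen–metal exchange and not by a directing effect. The forward step must exchange bromine without touching chlorine.

**4 ⇒ 3.** The cut is the C1'–Br bond. Compound 3 is symmetric and its two free ring positions are equivalent, so only one monobromide is possible. The forward step must stop at monobromination and avoid the benzylic position.

**3 ⇒ 1 (through 2).** The cut is the C3'–Cl bond. The carbon between the two methoxy groups is the one position that both groups direct a base to, so chlorine is placed there by lithiation and not by electrophilic substitution, which would favour other sites. Compound 1 is commercial.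

## Other disconnections considered

**Alternative 1:** formal [3+3] cyclocondensation that builds ring A.

- **Cut:** C3'–C4' and C1'–C6' of ring A.
- **Forward key step:** 4-chloro-1-methoxy-1,3-bis(trimethylsilyloxy)buta-1,3-diene A1 and 4,4-dimethoxybut-3-en-2-one A2 would be combined with TiCl4 in CH2Cl2 from −78 °C to room temperature. The chlorine-bearing terminal carbon of A1 adds to the ketene acetal carbon, the central carbon closes onto the ketone, and loss of water and methanol gives methyl 3-chloro-2-hydroxy-4-methoxy-6-methylbenzoate A3.
- **In its favour:** every substituent of ring A is placed by the connectivity of acyclic partners. O2' is born free and O4' is born methylated, so no late demethylation is needed. The conditions are cold.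
- **Against it here:** chlorine lowers the nucleophilicity of the attacking terminus. The two electrophilic carbons of A2 could be engaged in the reverse order, which would give a regioisomeric salicylate. A3 is a doubly ortho-substituted methyl salicylate whose ester must be hydrolysed and whose free phenol complicates activation before coupling to O4 of methyl 2,4-dihydroxy-6-methylbenzoate A4.
- **Comparison:**
  - Structure: the alternative builds the harder ring and buys ring B intact, which is better economy of effort than the chosen plan.
  - Mechanism: the two are equal, since both rely on polar matching and not on symmetry for orientation; the alternative runs under milder conditions, which is a point in its favour.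
  - Step economy: about equal (diene, annulation, hydrolysis, protection, coupling and deprotection against eight steps). The chosen plan is better in that the hindered ester is formed once, early, from a simple acid chloride, and no diol has to be acylated selectively.

**Alternative 2:** a symmetric aryne takes methyl and carboxyl in one pot.

- **Cut:** C6'–CH3 and C1'–CO2H of ring A.
- **Forward key step:** 5-bromo-2-chloro-1,3-dimethoxybenzene A6 would be deprotonated next to bromine by lithium 2,2,6,6-tetramethylpiperidide. Loss of LiBr gives 4-chloro-3,5-dimethoxybenzyne A7. CH3Li adds at the aryne carbon remote from the methoxy group, and CO2 traps the aryllithium to give 3-chloro-2,4-dimethoxy-6-methylbenzoic acid A8, which is the same compound as 7.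
- **In its favour:** two adjacent carbon substituents arrive in one operation. Either ortho hydrogen of A6 leads to the same aryne. The neighbouring methoxy group directs the addition by stabilising the aryl anion. The sequence ends at 7, so it is compatible with the chosen key step.
- **Against it here:**
  - A6 is not reachable by direct bromination of 2-chloro-1,3-dimethoxybenzene A5, which would be brominated at C4. It would need C–H borylation with [Ir(OMe)(cod)]2 and a bipyridine ligand followed by CuBr2, or purchase.
  - Three basic or nucleophilic lithium species compete. The amide may add to A7. The amine may protonate the aryl anion, which would give 3. CH3Li may be consumed by CO2 or may attack the lithium carboxylate.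
- **Comparison:**
  - Structure: equal, since both routes fix chlorine between the methoxy groups through a symmetric precursor.
  - Mechanism: the chosen three steps have no selectivity question at any stage, while the one-pot aryne sequence has several.
  - Step economy: the alternative is better if A6 is bought (one step to 7 against three) and equal if A6 must be made. It addresses ring A only.

**Alternative 3:** vinylketene acetal Diels–Alder onto a ring B alkynoate.

- **Cut:** C1'–C2' and C5'–C6' of ring A, with the ester between the rings already in place.
- **Forward key step:** [(2-chloro-1,3-dimethoxybuta-1,3-dien-1-yl)oxy]trimethylsilane A9 would be heated with 3-[(tert-butyldimethylsilyl)oxy]-4-(methoxycarbonyl)-5-methylphenyl but-2-ynoate A10. A10 would come from A4 by attaching the but-2-ynoyl group to O4 and a silyl group to O2. The cycloadduct loses methanol, and acidic work-up frees the new phenol to give the ring B silyl ether A11. Fluoride would then give 19.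
- **In its favour:** the hindered ester is never formed by acylation, because ring A is grown on an unhindered alkynoate. Ring A arrives with O2' free and O4' methylated. The nucleophilic CH2 terminus of the diene is strongly matched to the methyl-bearing β-carbon of the ynoate.
- **Against it here:** a β-methyl ynoate is a sluggish dienophile, and chlorine on the diene lowers its reactivity further. The diene is sensitive to moisture and could attack the aryl ester carbonyl instead of cycloadding. Aromatisation must expel methanol and not silanol, otherwise the C2' methyl ether results. A4 must be acylated selectively at O4.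
- **Comparison:**
  - Structure: the plans are mirror images. Each builds one ring by [4+2] on a preformed ester; the alternative builds ring A and the chosen plan builds ring B.
  - Mechanism: equal in type. The chosen plan is better in that loss of CO2 allows only one aromatisation outcome.
  - Step economy: the alternative is better on paper (about six or seven steps and no late BCl3). The chosen plan is preferred for its bench-stable diene and its better-precedented reaction class.

Key step: step 6

## Steps

Step 1
Reactants: 1 3,5-dimethoxytoluene (1,3-dimethoxy-5-methylbenzene)
Product: 3 2-chloro-1,3-dimethoxy-5-methylbenzene, via 2,6-dimethoxy-4-methylphenyllithium 2 (not isolated)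
Conditions: n-BuLi, THF, 0 °C → rt; then C2Cl6, −78 °C → rt
Reagents that add atoms: hexachloroethane, ClC(Cl)(Cl)C(Cl)(Cl)Cl (the chlorine of 3); n-butyllithium, [Li]CCCC (the lithium of intermediate 2 only)
Why: Directed ortho-metalation: both methoxy groups direct the base to the carbon between them, and aryllithium 2 takes chlorine from hexachloroethane with loss of tetrachloroethene. This places chlorine at the future C3' with no regiochemical alternative.

Step 2
Reactants: 3 2-chloro-1,3-dimethoxy-5-methylbenzene
Product: 4 2-bromo-4-chloro-3,5-dimethoxy-1-methylbenzene
Conditions: NBS, MeCN, 0 °C → rt, dark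
Reagents that add atoms: N-bromosuccinimide, BrN1C(=O)CCC1=O
Why: Electrophilic aromatic bromination: 3 is symmetric, its two free ring positions are equivalent, and each is para to one methoxy group and ortho to the other. One equivalent of NBS in a polar solvent without light should give the monobromide and leave the benzylic methyl alone.

Step 3
Reactants: 4 2-bromo-4-chloro-3,5-dimethoxy-1-methylbenzene
Product: 7 3-chloro-2,4-dimethoxy-6-methylbenzoic acid, via 3-chloro-2,4-dimethoxy-6-methylphenyllithium 5 (not isolated), via lithium 3-chloro-2,4-dimethoxy-6-methylbenzoate 6 (not isolated)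
Conditions: n-BuLi, THF, −78 °C; CO2 (g), −78 °C → rt; aq. HCl
Reagents that add atoms: carbon dioxide, O=C=O (the carboxyl group); n-butyllithium, [Li]CCCC (the lithium of intermediates 5 and 6 only)
Why: Bromine–lithium exchange at −78 °C is much faster than exchange of the aryl chloride or benzylic deprotonation. The hindered aryllithium 5 is trapped by the small electrophile CO2 (aryllithium carboxylation), and acidification of carboxylate 6 gives 7.

Step 4
Reactants: 7 3-chloro-2,4-dimethoxy-6-methylbenzoic acid; 8 4-hydroxy-6-methyl-2H-pyran-2-one (triacetic acid lactone)
Product: 10 6-methyl-2-oxo-2H-pyran-4-yl 3-chloro-2,4-dimethoxy-6-methylbenzoate, via 3-chloro-2,4-dimethoxy-6-methylbenzoyl chloride 9 (not isolated)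
Conditions: (COCl)2, DMF (cat.), CH2Cl2, 0 °C → rt, evaporate; then 8, Et3N, CH2Cl2, 0 °C → rt
Reagents that add atoms: oxalyl chloride, ClC(=O)C(Cl)=O (the acyl chlorine of intermediate 9 only)
Why: Acid chloride formation with catalytic DMF, then kinetically controlled O-acylation of the triethylammonium salt of the acidic enol 8. Low temperature and the absence of acyl-transfer catalysts such as 4-dimethylaminopyridine should prevent the shift of the acyl group from O4 to C3, which the bulk of the aroyl group also slows.

Step 5
Reactants: 11 methyl propiolate (methyl prop-2-ynoate); 12 2-isopropoxy-4,4,5,5-tetramethyl-1,3,2-dioxaborolane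
Product: 15 methyl 3-(4,4,5,5-tetramethyl-1,3,2-dioxaborolan-2-yl)prop-2-ynoate, via methyl 3-lithioprop-2-ynoate 13 (not isolated), via lithium alkynyl(isopropoxy)pinacolborate 14 (not isolated)
Conditions: n-BuLi, THF, −78 °C; 12, −78 °C; HCl in Et2O (1 equiv), −78 °C → rt; filtration, distillation
Reagents that add atoms: n-butyllithium, [Li]CCCC (the lithium of intermediates 13 and 14 only)
Why: Deprotonation of the acidic alkyne C–H gives acetylide 13, which adds to the boron of 12 to form ate complex 14. Anhydrous HCl then expels propan-2-ol (alkynylboronate synthesis from a lithium acetylide and an alkoxyboronate). Holding the mixture at −78 °C until the quench should suppress self-condensation of the lithiated ynoate.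

Step 6
Reactants: 10 6-methyl-2-oxo-2H-pyran-4-yl 3-chloro-2,4-dimethoxy-6-methylbenzoate; 15 methyl 3-(4,4,5,5-tetramethyl-1,3,2-dioxaborolan-2-yl)prop-2-ynoate
Product: 17 4-(methoxycarbonyl)-3-methyl-5-(4,4,5,5-tetramethyl-1,3,2-dioxaborolan-2-yl)phenyl 3-chloro-2,4-dimethoxy-6-methylbenzoate, via 2-oxabicyclo[2.2.2]octa-5,7-dien-3-one cycloadduct 16 (not isolated)
Conditions: o-dichlorobenzene, 160 °C, sealed tube, argon (15 in 2.5-fold excess)
Reagents that add atoms: none
Why: The diene C3=C4–C5=C6 of pyrone 10 and the electron-poor triple bond of 15 should combine in a concerted, asynchronous [4+2] cycloaddition of normal electron demand to give bridged lactone 16, which at this temperature loses CO2 by retro-[4+2] and so gives the benzene ring of 17 directly. The closest known reaction type is the thermal benzannulation of 2-pyrones with alkynylboronates, which gives arylboronates after extrusion of CO2. Ring B is closed by an intermolecular cycloaddition that forms C1–C6 and C2–C3 in one suprafacial event, not by cyclisation of a chain, and aromatisation makes the sequence irreversible. No stereocenter remains: the two bridgehead centres of 16 form as a racemic pair fixed by the bicycle and disappear when CO2 leaves. The step needs regioselectivity, with boron at C2 and the ester at C1. The aroyloxy donor on C4 gives pyrone C3 the larger HOMO coefficient and the ester makes the boron-bearing β-carbon of 15 the more electrophilic alkyne carbon, so C3 should bond to the carbon that carries boron and C6 to the carbon that carries CO2CH3. Steric effects point the same way, because the bulky pinacol boronate then lies beside the unsubstituted C3–H terminus and not beside the C6 methyl group. The doubly ortho-substituted aroyl ester should be too hindered to transfer its acyl group at this temperature, the ring A methyl ethers are inert, and the excess of 15 allows for its volatility and slow protodeboronation.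

Step 7
Reactants: 17 4-(methoxycarbonyl)-3-methyl-5-(4,4,5,5-tetramethyl-1,3,2-dioxaborolan-2-yl)phenyl 3-chloro-2,4-dimethoxy-6-methylbenzoate
Product: 18 3-hydroxy-4-(methoxycarbonyl)-5-methylphenyl 3-chloro-2,4-dimethoxy-6-methylbenzoate
Conditions: NaBO3·4H2O, THF/H2O (1:1), rt; aq. NH4Cl
Reagents that add atoms: sodium perborate tetrahydrate NaBO3·4H2O, [Na+].[O-]OB=O.O.O.O.O (the oxygen of the new phenol)
Why: Oxidative cleavage of the aryl C–B bond: the peroxoborate adds to boron, the aryl group migrates from boron to oxygen, and hydrolysis of the borate gives the phenol at the same carbon. The medium is only mildly basic, and both esters are flanked by ortho substituents, so they should survive.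

Step 8
Reactants: 18 3-hydroxy-4-(methoxycarbonyl)-5-methylphenyl 3-chloro-2,4-dimethoxy-6-methylbenzoate
Product: 19 3-hydroxy-4-(methoxycarbonyl)-5-methylphenyl 3-chloro-2-hydroxy-4-methoxy-6-methylbenzoate (target CNP0146021.0)
Conditions: BCl3 (3 equiv), CH2Cl2, −78 → 0 °C; then H2O
Reagents that add atoms: none
Why: Chelation-assisted Lewis-acid ether cleavage: BCl3 binds between the depside carbonyl oxygen and the crowded C2' methoxy oxygen, and chloride removes the methyl group by SN2 as chloromethane. The C4' methoxy group has no chelating neighbour and the methyl ester needs far more forcing conditions, so both should remain. The ring B phenol is only borylated in passing and is freed again on hydrolysis.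

## Compound list

1 | 3,5-dimethoxytoluene (1,3-dimethoxy-5-methylbenzene) | Cc1cc(OC)cc(OC)c1 | starting material
2 | 2,6-dimethoxy-4-methylphenyllithium | [Li]c1c(OC)cc(C)cc1OC | intermediate
3 | 2-chloro-1,3-dimethoxy-5-methylbenzene | Cc1cc(OC)c(Cl)c(OC)c1 | intermediate
4 | 2-bromo-4-chloro-3,5-dimethoxy-1-methylbenzene | Cc1cc(OC)c(Cl)c(OC)c1Br | intermediate
5 | 3-chloro-2,4-dimethoxy-6-methylphenyllithium | [Li]c1c(C)cc(OC)c(Cl)c1OC | intermediate
6 | lithium 3-chloro-2,4-dimethoxy-6-methylbenzoate | [Li+].[O-]C(=O)c1c(C)cc(OC)c(Cl)c1OC | intermediate
7 | 3-chloro-2,4-dimethoxy-6-methylbenzoic acid | OC(=O)c1c(C)cc(OC)c(Cl)c1OC | intermediate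
8 | 4-hydroxy-6-methyl-2H-pyran-2-one (triacetic acid lactone) | Cc1cc(O)cc(=O)o1 | starting material
9 | 3-chloro-2,4-dimethoxy-6-methylbenzoyl chloride | ClC(=O)c1c(C)cc(OC)c(Cl)c1OC | intermediate
10 | 6-methyl-2-oxo-2H-pyran-4-yl 3-chloro-2,4-dimethoxy-6-methylbenzoate | Cc1cc(OC(=O)c2c(C)cc(OC)c(Cl)c2OC)cc(=O)o1 | intermediate
11 | methyl propiolate (methyl prop-2-ynoate) | C#CC(=O)OC | starting material
12 | 2-isopropoxy-4,4,5,5-tetramethyl-1,3,2-dioxaborolane | CC(C)OB1OC(C)(C)C(C)(C)O1 | starting material
13 | methyl 3-lithioprop-2-ynoate | [Li]C#CC(=O)OC | intermediate
14 | lithium (3-methoxy-3-oxoprop-1-yn-1-yl)(propan-2-yloxy)(2,3-dimethylbutane-2,3-diolato)borate | [Li+].COC(=O)C#C[B-]1(OC(C)C)OC(C)(C)C(C)(C)O1 | intermediate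
15 | methyl 3-(4,4,5,5-tetramethyl-1,3,2-dioxaborolan-2-yl)prop-2-ynoate | COC(=O)C#CB1OC(C)(C)C(C)(C)O1 | intermediate
16 | methyl 8-[(3-chloro-2,4-dimethoxy-6-methylbenzoyl)oxy]-1-methyl-3-oxo-5-(4,4,5,5-tetramethyl-1,3,2-dioxaborolan-2-yl)-2-oxabicyclo[2.2.2]octa-5,7-diene-6-carboxylate (racemic; bridgehead configuration fixed by the bicycle) | CC12OC(=O)C(C(OC(=O)c3c(C)cc(OC)c(Cl)c3OC)=C1)C(B4OC(C)(C)C(C)(C)O4)=C2C(=O)OC | intermediate
17 | 4-(methoxycarbonyl)-3-methyl-5-(4,4,5,5-tetramethyl-1,3,2-dioxaborolan-2-yl)phenyl 3-chloro-2,4-dimethoxy-6-methylbenzoate | COC(=O)c1c(C)cc(OC(=O)c2c(C)cc(OC)c(Cl)c2OC)cc1B3OC(C)(C)C(C)(C)O3 | intermediate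
18 | 3-hydroxy-4-(methoxycarbonyl)-5-methylphenyl 3-chloro-2,4-dimethoxy-6-methylbenzoate | COC(=O)c1c(C)cc(OC(=O)c2c(C)cc(OC)c(Cl)c2OC)cc1O | intermediate
19 | 3-hydroxy-4-(methoxycarbonyl)-5-methylphenyl 3-chloro-2-hydroxy-4-methoxy-6-methylbenzoate | COC(=O)c1c(C)cc(OC(=O)c2c(C)cc(OC)c(Cl)c2O)cc1O | target

## Step count and least certain steps

Total step count: 8. Longest linear sequence: 7 steps (steps 1, 2, 3, 4, 6, 7, 8); step 5 is a one-step branch.

**Step 6 (key step).**
- *Risk:* the cycloaddition may be too slow at temperatures that the alkynylboronate tolerates, because the diene is only moderately electron-rich and the alkyne is disubstituted. Long heating then invites protodeboronation of the alkyne, oligomerisation of the ynoate and an acyl shift from oxygen to carbon in the pyrone. The orientation may also be only partly controlled, since boron and the ester polarise the alkyne in opposite senses.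
- *Fallback:* give up the ring construction and acylate a preformed ring B. Acid chloride 9, generated from 7 as in step 4, would be treated with methyl 2,4-dihydroxy-6-methylbenzoate F1 (a purchased building block) and Et3N in CH2Cl2 at 0 °C. The 4-hydroxyl is the more acidic and is not hydrogen-bonded to the ester, so it should be acylated in preference to the 2-hydroxyl. This sets out from 7 and comes back to the route at 18, so that steps 5 to 7 are bypassed.

**Step 5.**
- *Risk:* the lithiated ynoate may self-condense by conjugate addition if the temperature rises before boron is attached. The electron-poor alkynyl–boron bond may also be protonated during the acid quench or the distillation, because both the ate complex and the product are cleaved by traces of water or excess acid.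
- *Fallback:* a base-free tin-to-boron exchange. Compound 11 and Bu3SnOMe (neat, rt, methanol removed under vacuum) should give methyl 3-(tributylstannyl)prop-2-ynoate F2. BCl3 in CH2Cl2 at −78 °C should exchange tin for boron to give methyl 3-(dichloroboranyl)prop-2-ynoate F3, which is not isolated. 2,3-Dimethyl-2,3-bis(trimethylsilyloxy)butane would then close the dioxaborolane without releasing acid. This sets out from 11 and comes back at 15.

**Step 4.**
- *Risk:* the pyronate is ambident, and the amine base or its hydrochloride can move the aroyl group from O4 to C3. The doubly ortho-substituted acid chloride may also acylate so slowly that hydrolysis of the acid chloride or of the activated enol ester competes during work-up.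
- *Fallback:* a neutral acyl transfer driven by silicon–fluorine bond formation. Compound 7 with cyanuric fluoride and pyridine in CH2Cl2 should give 3-chloro-2,4-dimethoxy-6-methylbenzoyl fluoride F4. Compound 8 with hexamethyldisilazane should give 6-methyl-4-[(trimethylsilyl)oxy]-2H-pyran-2-one F5. The two would be combined with catalytic CsF in MeCN, so that no amine is present when the ester forms. This sets out from 7 and 8 and comes back at 10.

**Step 8.**
- *Risk:* loss of chemoselectivity. Once the ring B phenol is bound to boron as a chelate with its neighbouring methyl ester, that ester is activated towards chloride. The C4' methoxy group may also be cleaved slowly if the mixture warms or stands.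
- *Fallback:* move the demethylation ahead of ring B formation, where neither the methyl ester nor the second phenol exists.
  - Compound 10 with BCl3 (CH2Cl2, −78 → 0 °C) should give 6-methyl-2-oxo-2H-pyran-4-yl 3-chloro-2-hydroxy-4-methoxy-6-methylbenzoate F6.
  - AcCl and Et3N in CH2Cl2 at 0 °C would mask the phenol as 6-methyl-2-oxo-2H-pyran-4-yl 2-acetoxy-3-chloro-4-methoxy-6-methylbenzoate F7.
  - Cycloaddition with 15 under the conditions of step 6 should pass through methyl 8-[(2-acetoxy-3-chloro-4-methoxy-6-methylbenzoyl)oxy]-1-methyl-3-oxo-5-(4,4,5,5-tetramethyl-1,3,2-dioxaborolan-2-yl)-2-oxabicyclo[2.2.2]octa-5,7-diene-6-carboxylate F8 (not isolated) to 4-(methoxycarbonyl)-3-methyl-5-(4,4,5,5-tetramethyl-1,3,2-dioxaborolan-2-yl)phenyl 2-acetoxy-3-chloro-4-methoxy-6-methylbenzoate F9.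
  - NaBO3·4H2O in THF/H2O should then oxidise the C–B bond and remove the unhindered aryl acetate by perhydrolysis in the same operation.
  
  This sets out from 10 and comes back at 19.

## Further compounds

F1 | step 6 | methyl 2,4-dihydroxy-6-methylbenzoate (methyl orsellinate, purchased building block) | COC(=O)c1c(C)cc(O)cc1O
F2 | step 5 | methyl 3-(tributylstannyl)prop-2-ynoate | CCCC[Sn](CCCC)(CCCC)C#CC(=O)OC
F3 | step 5 | methyl 3-(dichloroboranyl)prop-2-ynoate | COC(=O)C#CB(Cl)Cl
F4 | step 4 | 3-chloro-2,4-dimethoxy-6-methylbenzoyl fluoride | FC(=O)c1c(C)cc(OC)c(Cl)c1OC
F5 | step 4 | 6-methyl-4-[(trimethylsilyl)oxy]-2H-pyran-2-one | Cc1cc(O[Si](C)(C)C)cc(=O)o1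
F6 | step 8 | 6-methyl-2-oxo-2H-pyran-4-yl 3-chloro-2-hydroxy-4-methoxy-6-methylbenzoate | Cc1cc(OC(=O)c2c(C)cc(OC)c(Cl)c2O)cc(=O)o1
F7 | step 8 | 6-methyl-2-oxo-2H-pyran-4-yl 2-acetoxy-3-chloro-4-methoxy-6-methylbenzoate | Cc1cc(OC(=O)c2c(C)cc(OC)c(Cl)c2OC(C)=O)cc(=O)o1
F8 | step 8 | methyl 8-[(2-acetoxy-3-chloro-4-methoxy-6-methylbenzoyl)oxy]-1-methyl-3-oxo-5-(4,4,5,5-tetramethyl-1,3,2-dioxaborolan-2-yl)-2-oxabicyclo[2.2.2]octa-5,7-diene-6-carboxylate (racemic) | CC12OC(=O)C(C(OC(=O)c3c(C)cc(OC)c(Cl)c3OC(C)=O)=C1)C(B4OC(C)(C)C(C)(C)O4)=C2C(=O)OC
F9 | step 8 | 4-(methoxycarbonyl)-3-methyl-5-(4,4,5,5-tetramethyl-1,3,2-dioxaborolan-2-yl)phenyl 2-acetoxy-3-chloro-4-methoxy-6-methylbenzoate | COC(=O)c1c(C)cc(OC(=O)c2c(C)cc(OC)c(Cl)c2OC(C)=O)cc1B3OC(C)(C)C(C)(C)O3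
A1 | alternative 1 | 4-chloro-1-methoxy-1,3-bis(trimethylsilyloxy)buta-1,3-diene (double-bond geometry not defined) | COC(O[Si](C)(C)C)=CC(O[Si](C)(C)C)=CCl
A2 | alternative 1 | 4,4-dimethoxybut-3-en-2-one | CC(=O)C=C(OC)OC
A3 | alternative 1 | methyl 3-chloro-2-hydroxy-4-methoxy-6-methylbenzoate | COC(=O)c1c(C)cc(OC)c(Cl)c1O
A4 | alternative 1 | methyl 2,4-dihydroxy-6-methylbenzoate | COC(=O)c1c(C)cc(O)cc1O
A5 | alternative 2 | 2-chloro-1,3-dimethoxybenzene | COc1cccc(OC)c1Cl
A6 | alternative 2 | 5-bromo-2-chloro-1,3-dimethoxybenzene | COc1cc(Br)cc(OC)c1Cl
A7 | alternative 2 | 4-chloro-3,5-dimethoxybenzyne | COC1=C(Cl)C(OC)=CC#C1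
A8 | alternative 2 | 3-chloro-2,4-dimethoxy-6-methylbenzoic acid | COc1cc(C)c(C(=O)O)c(OC)c1Cl
A9 | alternative 3 | [(2-chloro-1,3-dimethoxybuta-1,3-dien-1-yl)oxy]trimethylsilane (double-bond geometry not defined) | COC(=C)C(Cl)=C(OC)O[Si](C)(C)C
A10 | alternative 3 | 3-[(tert-butyldimethylsilyl)oxy]-4-(methoxycarbonyl)-5-methylphenyl but-2-ynoate | CC#CC(=O)Oc1cc(C)c(C(=O)OC)c(O[Si](C)(C)C(C)(C)C)c1
A11 | alternative 3 | 3-[(tert-butyldimethylsilyl)oxy]-4-(methoxycarbonyl)-5-methylphenyl 3-chloro-2-hydroxy-4-methoxy-6-methylbenzoate | COC(=O)c1c(C)cc(OC(=O)c2c(C)cc(OC)c(Cl)c2O)cc1O[Si](C)(C)C(C)(C)C
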